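**Assumption:** Genistein (1) is taken as a commercial starting material, and its chelated 5‑OH is not alkylated by K2CO3/allyl bromide. Lupalbigenin has no stereocenters, so no stereochemistry has to be set.

## Retrosynthetic overview
1. Lupalbigenin (6) is 6,3'‑diprenylgenistein. Both prenyl groups come from allyl groups by cross‑metathesis with 2‑methyl‑2‑butene, which avoids the reverse‑prenyl product a prenyl Claisen would give.
2. The two allyl groups come from one double aromatic Claisen rearrangement of 7,4'‑di‑O‑allylgenistein. The 4'‑allyl ether can only go to C3'. The chelated 5‑OH fixes the A‑ring bond order so the 7‑allyl ether goes mainly to C6 rather than C8.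
3. 7,4'‑Di‑O‑allylgenistein comes from genistein by selective alkylation of the 7‑OH and 4'‑OH.
4. No ring is built. The chromone and both arene rings are already present in genistein.

## Route

**Step 1**
Reactants: 1 genistein (5,7,4'‑trihydroxyisoflavone); 2 allyl bromide
Product: 3 7,4'‑di‑O‑allylgenistein
Conditions: 2 (2.5 equiv), K2CO3 (3 equiv), cat. KI, acetone, reflux, 12 h
Reagents that add atoms: allyl bromide, C=CCBr
Why: The 7‑OH and 4'‑OH are the acidic, non‑chelated phenols, so Williamson O‑alkylation occurs there. The 5‑OH is H‑bonded to the C4 carbonyl and stays free.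

**Step 2**
Reactants: 3 7,4'‑di‑O‑allylgenistein
Product: 4 6,3'‑diallylgenistein (5,7,4'‑trihydroxy‑6,3'‑diallylisoflavone)
Conditions: N,N‑diethylaniline, 200–210 °C, sealed tube, Ar, 4–6 h (or microwave); silica chromatography to remove the 8‑allyl isomer
Reagents that add atoms: none
Why: Double aromatic Claisen ([3,3]‑sigmatropic) rearrangement of the two aryl allyl ethers. Each allyl group migrates to an ortho carbon with the terminal CH2 bonding to the ring, so the allyl chain is unbranched. The 4'‑ether has equivalent ortho positions, giving 3'. In the 7‑ether, 5‑OH chelation gives the C6=C7 bond more double‑bond character, which favours C6. The minor 8‑allyl isomer is removed by chromatography.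

**Step 3**
Reactants: 4 6,3'‑diallylgenistein; 5 2‑methyl‑2‑butene
Product: 6 lupalbigenin
Conditions: 5 (40 equiv), Hoveyda–Grubbs II (2 × 5 mol%), 1,4‑benzoquinone (10 mol%), CH2Cl2, 40 °C, sealed tube, 16 h
Reagents that add atoms: 2‑methyl‑2‑butene, CC=C(C)C
Why: Olefin cross‑metathesis of each terminal allyl group with excess 2‑methyl‑2‑butene gives the trisubstituted prenyl alkene and volatile propene. Benzoquinone suppresses Ru–H isomerisation of the allyl groups. The free phenols and the chromone survive.

## Compound list
1 | genistein | O=c1c(-c2ccc(O)cc2)coc2cc(O)cc(O)c12 | starting material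
2 | allyl bromide | C=CCBr | starting material
3 | 7,4'‑di‑O‑allylgenistein | C=CCOc1ccc(cc1)-c1coc2cc(OCC=C)cc(O)c2c1=O | intermediate
4 | 6,3'‑diallylgenistein | C=CCc1cc(ccc1O)-c1coc2cc(O)c(CC=C)c(O)c2c1=O | intermediate
5 | 2‑methyl‑2‑butene | CC=C(C)C | starting material
6 | lupalbigenin (5,7,4'‑trihydroxy‑6,3'‑diprenylisoflavone; achiral) | CC(C)=CCc1cc(-c2coc3cc(O)c(CC=C(C)C)c(O)c3c2=O)ccc1O | target

**Total step count:** 3. **Longest linear sequence:** 3 (1 → 3 → 4 → 6).

## Three steps most likely to fail
1. **Step 2, C6 versus C8 selectivity and thermal yield.** The 5‑OH bias for C6 may be only partial, and some decomposition may occur at 200 °C.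
   - Fallback: build the prenylated A ring first. Acylate 2‑prenylphloroglucinol with 3‑prenyl‑4‑hydroxyphenylacetic acid (BF3·Et2O) to give the deoxybenzoin, then close the chromone with BF3·Et2O/DMF/MsCl.
2. **Step 3, cross‑metathesis on a polyphenol.** Allyl‑to‑propenyl isomerisation, phenol poisoning of the Ru catalyst, or incomplete double conversion are all possible.
   - Fallback: cleave the allyl groups to aldehydes (OsO4/NaIO4, after protecting the phenols as MOM ethers), then do a double Wittig olefination with isopropylidene‑triphenylphosphorane (from Ph3P+CHMe2 I⁻, KOtBu). Remove the MOM groups at the end.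
3. **Step 1, selective bis‑O‑allylation.** Mixtures of mono‑, bis‑ and 5,7,4'‑tri‑O‑allyl products are possible.
   - Fallback: go stepwise. Alkylate the 7‑OH selectively (1.05 equiv allyl bromide, K2CO3, acetone, rt) and Claisen‑rearrange it. Then allylate the 4'‑OH and do a second Claisen, so each alkylation and rearrangement is controlled separately.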